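## Retrosynthetic overview

1. Target = 5,7-dihydroxyflavone carrying a trans-(2R,3R)-3-aryl-2-hydroxymethyl-8-methoxy-1,4-benzodioxane. The pyranone ring is formed last, by cyclodehydration of a 1,3-diketone made by Claisen condensation of benzodioxane methyl ester **8** with acetophenone **9**.
2. The 1,4-dioxane ring is closed by intramolecular Pd C–O coupling of an aryl bromide with the benzylic alcohol (retention), so the open-chain syn relationship becomes the trans ring.
3. Both stereocentres come from one Evans syn glycolate aldol between an aryloxyacetyl oxazolidinone and O-benzylsyringaldehyde.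
4. The C(sp3)–O bond to the B-ring 4-oxygen comes from phenol alkylation of methyl 5-bromovanillate, which fixes the regiochemistry (4-O on the CH2OH carbon, 3-O on the benzylic carbon).
5. Ring order: three purchased arenes → dioxane ring → pyranone ring → global debenzylation.

Assumption: compounds **1**, **2**, **4** and **9** are treated as catalogue chemicals; each is otherwise one routine step from a common precursor.

## Route

**Step 1**
Reactants: **1** methyl 3-bromo-4-hydroxy-5-methoxybenzoate; **2** (S)-4-benzyl-3-(chloroacetyl)oxazolidin-2-one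
Product: **3** (S)-4-benzyl-3-{2-[2-bromo-6-methoxy-4-(methoxycarbonyl)phenoxy]acetyl}oxazolidin-2-one
Conditions: K2CO3, NaI (cat.), acetone, 50 °C
Reagents that add atoms: none
Why: Finkelstein-assisted Williamson etherification; the acidic, hindered phenoxide displaces the activated α-halide rather than attacking the imide carbonyl, and no stereocentre is formed.

**Step 2**
Reactants: **3**; **4** 4-(benzyloxy)-3,5-dimethoxybenzaldehyde
Product: **5** (S)-4-benzyl-3-[(2S,3R)-3-[4-(benzyloxy)-3,5-dimethoxyphenyl]-2-[2-bromo-6-methoxy-4-(methoxycarbonyl)phenoxy]-3-hydroxypropanoyl]oxazolidin-2-one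
Conditions: Bu2BOTf, i-Pr2NEt, CH2Cl2, −78 → 0 °C; then **4**, −78 → 0 °C; pH 7 buffer, H2O2, MeOH
Reagents that add atoms: none
Why: Evans boron glycolate aldol; the Z-boron enolate reacts through a Zimmerman–Traxler chair on the face away from the auxiliary benzyl group, giving the 2,3-syn (2S,3R) adduct and setting both target stereocentres.

**Step 3**
Reactants: **5**
Product: **6** methyl 4-{[(1R,2R)-1-[4-(benzyloxy)-3,5-dimethoxyphenyl]-1,3-dihydroxypropan-2-yl]oxy}-3-bromo-5-methoxybenzoate
Conditions: NaBH4, THF/H2O (4:1), 0 °C → rt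
Reagents that add atoms: none
Why: Reductive cleavage of the activated N-acyl oxazolidinone to the primary alcohol; the aryl methyl ester and aryl bromide are inert to NaBH4 and no stereocentre is touched (the descriptor at C2 changes only through CIP priorities).

**Step 4**
Reactants: **6**
Product: **7** methyl 4-{[(1R,2R)-1-[4-(benzyloxy)-3,5-dimethoxyphenyl]-3-[(tert-butyldimethylsilyl)oxy]-1-hydroxypropan-2-yl]oxy}-3-bromo-5-methoxybenzoate
Conditions: TBSCl, imidazole, CH2Cl2, 0 °C
Reagents that add atoms: TBSCl, CC(C)(C)[Si](C)(C)Cl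
Why: Sterically controlled silylation of the primary over the hindered benzylic secondary alcohol; this blocks the competing seven-membered ring closure and protects the alcohol in the Claisen step.

**Step 5**
Reactants: **7**
Product: **8** methyl (2R,3R)-3-[4-(benzyloxy)-3,5-dimethoxyphenyl]-2-{[(tert-butyldimethylsilyl)oxy]methyl}-8-methoxy-2,3-dihydro-1,4-benzodioxine-6-carboxylate
Conditions: Pd(OAc)2 (5 mol %), 2-(di-tert-butylphosphino)-1,1'-binaphthyl (6 mol %), Cs2CO3, toluene, 80 °C
Reagents that add atoms: none
Why: Buchwald intramolecular Pd-catalysed aryl etherification forming the six-membered ring; the carbinol C–O bond is not broken, so both centres are retained and the syn diol pattern gives the trans-(2R,3R) benzodioxane.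

**Step 6**
Reactants: **8**; **9** 1-[2,4-bis(benzyloxy)-6-hydroxyphenyl]ethanone
Product: **10** 1-[2,4-bis(benzyloxy)-6-hydroxyphenyl]-3-[(2R,3R)-3-[4-(benzyloxy)-3,5-dimethoxyphenyl]-2-{[(tert-butyldimethylsilyl)oxy]methyl}-8-methoxy-2,3-dihydro-1,4-benzodioxin-6-yl]propane-1,3-dione
Conditions: **9**, LiHMDS (4 equiv), THF, −78 → −10 °C; then **8**, −78 °C → rt
Reagents that add atoms: none
Why: Crossed Claisen condensation of the acetophenone lithium dianion with the non-enolisable methyl ester (the diketone of a Baker–Venkataraman flavone synthesis); the benzodioxane C–H bonds are not acidic, so the stereocentres are safe.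

**Step 7**
Reactants: **10**
Product: **11** 5,7-bis(benzyloxy)-2-[(2R,3R)-3-[4-(benzyloxy)-3,5-dimethoxyphenyl]-2-(hydroxymethyl)-8-methoxy-2,3-dihydro-1,4-benzodioxin-6-yl]-4H-chromen-4-one
Conditions: conc. HCl (cat.), MeOH/THF, 60 °C
Reagents that add atoms: none
Why: Acid-catalysed cyclodehydration of the o-hydroxyaryl 1,3-diketone to the flavone, with the same acid removing the primary TBS ether; any reversible benzylic ionisation would re-close to the favoured trans isomer because C2 is fixed.

**Step 8**
Reactants: **11**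
Product: **12** palstatin, 5,7-dihydroxy-2-[(2R,3R)-3-(4-hydroxy-3,5-dimethoxyphenyl)-2-(hydroxymethyl)-8-methoxy-2,3-dihydro-1,4-benzodioxin-6-yl]-4H-chromen-4-one
Conditions: H2 (1 atm), 10% Pd/C, THF/MeOH, rt
Reagents that add atoms: none
Why: Hydrogenolysis of the three O-benzyl ethers; the flavone enone and the cyclic secondary benzylic ether react much more slowly at 1 atm and rt, so the stereocentres are untouched.

## Compound list

1 | methyl 3-bromo-4-hydroxy-5-methoxybenzoate | COC(=O)c1cc(Br)c(O)c(OC)c1 | starting material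
2 | (S)-4-benzyl-3-(chloroacetyl)oxazolidin-2-one | ClCC(=O)N1C(=O)OC[C@@H]1Cc1ccccc1 | starting material
3 | (S)-4-benzyl-3-{2-[2-bromo-6-methoxy-4-(methoxycarbonyl)phenoxy]acetyl}oxazolidin-2-one | COC(=O)c1cc(Br)c(OCC(=O)N2C(=O)OC[C@@H]2Cc2ccccc2)c(OC)c1 | intermediate
4 | 4-(benzyloxy)-3,5-dimethoxybenzaldehyde | COc1cc(C=O)cc(OC)c1OCc1ccccc1 | starting material
5 | (2S,3R)-syn aldol adduct on the (S)-oxazolidinone | COC(=O)c1cc(Br)c(O[C@@H]([C@H](O)c2cc(OC)c(OCc3ccccc3)c(OC)c2)C(=O)N2C(=O)OC[C@@H]2Cc2ccccc2)c(OC)c1 | intermediate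
6 | methyl 4-{[(1R,2R)-1-[4-(benzyloxy)-3,5-dimethoxyphenyl]-1,3-dihydroxypropan-2-yl]oxy}-3-bromo-5-methoxybenzoate | COC(=O)c1cc(Br)c(O[C@H](CO)[C@H](O)c2cc(OC)c(OCc3ccccc3)c(OC)c2)c(OC)c1 | intermediate
7 | primary TBS ether of 6 | COC(=O)c1cc(Br)c(O[C@H](CO[Si](C)(C)C(C)(C)C)[C@H](O)c2cc(OC)c(OCc3ccccc3)c(OC)c2)c(OC)c1 | intermediate
8 | methyl (2R,3R)-3-[4-(benzyloxy)-3,5-dimethoxyphenyl]-2-(TBSO-methyl)-8-methoxy-2,3-dihydro-1,4-benzodioxine-6-carboxylate | COc1cc([C@H]2Oc3cc(C(=O)OC)cc(OC)c3O[C@@H]2CO[Si](C)(C)C(C)(C)C)cc(OC)c1OCc1ccccc1 | intermediate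
9 | 1-[2,4-bis(benzyloxy)-6-hydroxyphenyl]ethanone | CC(=O)c1c(O)cc(OCc2ccccc2)cc1OCc1ccccc1 | starting material
10 | 1,3-diketone from 8 + 9 | COc1cc([C@H]2Oc3cc(C(=O)CC(=O)c4c(O)cc(OCc5ccccc5)cc4OCc4ccccc4)cc(OC)c3O[C@@H]2CO[Si](C)(C)C(C)(C)C)cc(OC)c1OCc1ccccc1 | intermediate
11 | tri-O-benzyl palstatin | COc1cc([C@H]2Oc3cc(-c4cc(=O)c5c(OCc6ccccc6)cc(OCc6ccccc6)cc5o4)cc(OC)c3O[C@@H]2CO)cc(OC)c1OCc1ccccc1 | intermediate
12 | palstatin | COc1cc([C@H]2Oc3cc(-c4cc(=O)c5c(O)cc(O)cc5o4)cc(OC)c3O[C@@H]2CO)cc(OC)c1O | target

## Summary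

Total steps: 8. Longest linear sequence: 8 (from **1**; **2**, **4** and **9** enter as purchased partners).

Steps most likely to fail, with fallbacks:

- **Step 5 (Pd C–O ring closure).** A hindered secondary benzylic alkoxide can undergo β-hydride elimination or hydrodebromination instead of coupling. Fallback: convert the aryl bromide of **7** to the phenol (Miyaura borylation, then H2O2) and close the dioxane by acid-promoted SN1 etherification at the benzylic carbon (TFA or BF3·OEt2). This converges on the thermodynamic trans isomer while C2 stays fixed.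
- **Step 6 (Claisen condensation with an electron-rich methyl benzoate).** The ester may be too unreactive toward the dianion. Fallback: reduce the ester to the benzylic alcohol (DIBAL-H), oxidise to the aldehyde (MnO2), run a Claisen–Schmidt condensation with **9** to the 2'-hydroxychalcone, and cyclise oxidatively with I2/DMSO to the same flavone **11** after desilylation.
- **Step 2 (Evans aldol with a bulky 2,6-disubstituted aryloxy enolate and a deactivated aldehyde).** Conversion or diastereoselectivity may be poor. Fallback: C-acylate the enolate of the corresponding methyl aryloxyacetate with 4-(benzyloxy)-3,5-dimethoxybenzoyl chloride, then set both centres by Ru(II)–TsDPEN transfer hydrogenation with dynamic kinetic resolution (syn-selective). NaBH4 reduction then gives **6**.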